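**Retrosynthetic overview**

1. Numbering: ten-membered ring C1–C10 (C1 quaternary, methyl C15; OAc at C2 and C9); ring C = C1, C10–C14 (epoxide C11/C20); C16 on C5; lactone C7–O–C19–C17(C18)–C8; β is the face of C15.
2. The route rests on the cis,cis-diene C3=C4–C5=C6 of the ten-membered ring, flanked by oxygen at C2, C7 and C16. It is the conrotatory ring-opened form of a trans-fused cyclobutene (C3, C4, C5, C6) on an eight-membered enone (C1, C2, C3, C6–C10), so C4, C5 and C16 come from propargyl alcohol held on O7 by a Me2Si tether.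
3. Repairs: the tether is cut before the opening (with it in place C5=C6 would be a trans alkene in a seven-membered ring); C12/C13 (acetonide) are kept apart from C14 (silyl ether); C8 is carried as a PMB ether.
4. Ring order: ring C (Birch reduction–methylation, chelate-controlled aldol with a D-erythrose-derived C6–C9 aldehyde, dihydroxylation) → eight-membered ring (RCM, before C11 is methylenated) → cyclobutene and siloxane (hν) → ten-membered ring (thermal opening) → lactone (Reformatsky) → epoxide last.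

Key step: step 26

Assumption: the (S)-2-(methoxymethyl)pyrrolidine amide is taken to steer iodomethane to the enolate face that gives the (R) quaternary centre of 11; if the sense is the reverse, the (R)-amine is used.

Step 1
Reactants: 1 2,4-O-ethylidene-D-erythrose
Product: 2 (2R,4S,5R)-4-ethynyl-2-methyl-1,3-dioxan-5-ol
Conditions: dimethyl (1-diazo-2-oxopropyl)phosphonate, K2CO3, MeOH, 0 °C to rt
Reagents that add atoms: dimethyl (1-diazo-2-oxopropyl)phosphonate, COP(=O)(OC)C(=[N+]=[N-])C(C)=O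
Why: Ohira–Bestmann homologation should turn the equatorial aldehyde into the terminal alkyne (a vinyl group masked against OsO4) without touching the stereocentres.

Step 2
Reactants: 2 ethynyl dioxanol
Product: 3 PMB ether of 2
Conditions: NaH, 4-methoxybenzyl chloride, Bu4NI (cat.), DMF, 0 °C
Reagents that add atoms: 4-methoxybenzyl chloride, COc1ccc(CCl)cc1
Why: Williamson etherification of the only hydroxyl places the chelating PMB group on the future C8 oxygen.

Step 3
Reactants: 3 PMB ether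
Product: 4 (2R,3S)-2-[(4-methoxybenzyl)oxy]pent-4-yne-1,3-diol
Conditions: 1 M HCl, THF/H2O, 50 °C
Reagents that add atoms: none
Why: Acid hydrolysis of the ethylidene acetal should free the C7 and C9 hydroxyls while the PMB ether survives dilute acid.

Step 4
Reactants: 4 diol
Product: 5 bis(triethylsilyl) ether of 4
Conditions: Et3SiCl (2.5 equiv), imidazole, DMF, rt
Reagents that add atoms: chlorotriethylsilane, CC[Si](Cl)(CC)CC
Why: Silylation protects both hydroxyls so that the primary one can be addressed selectively in the next step.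

Step 5
Reactants: 5 bis-silyl ether
Product: 6 (2S,3S)-2-[(4-methoxybenzyl)oxy]-3-(triethylsilyloxy)pent-4-ynal (C9 aldehyde, C8, C7, C6)
Conditions: (COCl)2, DMSO, CH2Cl2, −78 to −30 °C; then Et3N, −78 °C
Reagents that add atoms: none
Why: Swern conditions are known to oxidise a primary triethylsilyl ether directly to the aldehyde and to spare the secondary one; at low temperature C8 should not epimerise.

Step 6
Reactants: 7 2,5-dimethoxybenzoyl chloride; 8 (S)-2-(methoxymethyl)pyrrolidine
Product: 9 (S)-(2,5-dimethoxyphenyl)[2-(methoxymethyl)pyrrolidin-1-yl]methanone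
Conditions: Et3N, CH2Cl2, 0 °C
Reagents that add atoms: none
Why: N-Acylation attaches the chiral auxiliary for the reductive alkylation.

Step 7
Reactants: 9 auxiliary benzamide
Product: 11 (R)-1-methyl-2,5-dimethoxycyclohexa-2,5-diene-1-carboxamide of the auxiliary, via potassium amide enolate 10 (not isolated)
Conditions: K, NH3(l), THF, t-BuOH (1 equiv), −78 °C; then MeI
Reagents that add atoms: iodomethane, CI
Why: Auxiliary-controlled Birch reduction–alkylation gives the chelated amide enolate, which is methylated on the face left open by the methoxymethyl arm, setting the quaternary centre C1.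

Step 8
Reactants: 11 diene amide
Product: 12 (R)-2,5-dimethoxy-1-methylcyclohexa-2,5-diene-1-carbaldehyde
Conditions: Cp2Zr(H)Cl (1.8 equiv), THF, rt; aqueous work-up
Reagents that add atoms: water, O
Why: Hydrozirconation of the tertiary amide and hydrolysis of the iminium formed should give the non-enolisable aldehyde and leave the enol ethers intact.

Step 9
Reactants: 12 aldehyde
Product: 13 propargylic alcohol (C2 carbinol, both epimers)
Conditions: ethynylmagnesium bromide, THF, −78 to 0 °C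
Reagents that add atoms: ethynylmagnesium bromide, C#C[Mg]Br
Why: Grignard addition brings in C3 as an alkyne; the configuration of C2 does not matter because C2 is oxidised in step 23.

Step 10
Reactants: 13 propargylic alcohol
Product: 14 propargylic pivalate
Conditions: pivaloyl chloride, DMAP, pyridine, 50 °C
Reagents that add atoms: pivaloyl chloride, CC(C)(C)C(Cl)=O
Why: Esterification gives a C2 protecting group that should withstand acid, Lewis acids, OsO4 and bulky hydride and is later removed reductively.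

Step 11
Reactants: 14 bis(enol ether)
Product: 15 1,4-dione (C11 and C14 ketones)
Conditions: 1 M HCl, THF, rt
Reagents that add atoms: water, O
Why: Hydrolysis of both methyl enol ethers unmasks the two ring C ketones.

Step 12
Reactants: 15 1,4-dione
Product: 16 enedione (C12=C13)
Conditions: IBX (1.5 equiv), DMSO/toluene, 70 °C
Reagents that add atoms: none
Why: IBX dehydrogenation of the ketone can only desaturate C12–C13 because C1 is quaternary, which leaves C10 as the single enolisable position.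

Step 13
Reactants: 16 enedione; 6 aldehyde
Product: 18 aldol adduct (C9–OH; C9 β on C10), via trimethylsilyl dienol ether 17 (not isolated)
Conditions: Me3SiOTf, Et3N, CH2Cl2, 0 °C; then added to 6 premixed with TiCl4, CH2Cl2, −78 °C
Reagents that add atoms: none
Why: Chelation-controlled Mukaiyama aldol: TiCl4 locks the aldehyde with the α-OPMB oxygen so that attack anti to the C7 branch gives C9–O syn to C8–O, the open transition state of the chelate gives the syn C9/C10 relation, and the enol silane reacts on the face of C10 away from the bulkier C1 side chain, placing C9 trans to C2.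

Step 14
Reactants: 18 aldol adduct
Product: 19 C9 TBS ether
Conditions: t-BuMe2SiOTf, 2,6-lutidine, CH2Cl2, −78 °C
Reagents that add atoms: tert-butyldimethylsilyl triflate, CC(C)(C)[Si](C)(C)OS(=O)(=O)C(F)(F)F
Why: Silylation under non-basic conditions protects the β-hydroxy ketone against retro-aldol and elimination.

Step 15
Reactants: 19 enedione
Product: 20 12α,13α-diol
Conditions: OsO4 (5 mol %), N-methylmorpholine N-oxide, acetone/H2O, rt
Reagents that add atoms: N-methylmorpholine N-oxide, C[N+]1([O-])CCOCC1; water, O (delivered through OsO4, O=[Os](=O)(=O)=O)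
Why: Catalytic syn-dihydroxylation: with the C2 and C9 chains trans-diequatorial the C1 methyl is axial and shields the β face, so the diol should form cis to the C2 chain; the terminal alkynes are inert.

Step 16
Reactants: 20 diol
Product: 21 12,13-acetonide
Conditions: 2-methoxypropene, PPTS (cat.), CH2Cl2, 0 °C
Reagents that add atoms: 2-methoxypropene, COC(C)=C
Why: Acetonide formation on the cis-diol sets C12/C13 apart from C14 for the later ester pattern.

Step 17
Reactants: 21 bis-alkyne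
Product: 22 bis-vinyl compound
Conditions: H2 (1 atm), Pd on CaCO3 poisoned with Pb(OAc)2, quinoline, EtOAc, rt
Reagents that add atoms: none
Why: Lindlar semihydrogenation converts both terminal alkynes into the vinyl groups for metathesis.

Step 18
Reactants: 22 diene
Product: 23 cyclooctene (C3=C6, cis)
Conditions: second-generation Grubbs catalyst (H2IMes)(PCy3)Cl2Ru=CHPh (10 mol %), CH2Cl2 (0.002 M), 40 °C
Reagents that add atoms: none
Why: Ring-closing metathesis between two chains held trans-diequatorial on ring C gives the cis cyclooctene; C11 is still a ketone, so no six-membered closure onto a C11 methylene can compete.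

Step 19
Reactants: 23 diketone
Product: 24 C11 methylene compound
Conditions: Zn, CH2Br2, TiCl4, THF/CH2Cl2, 0 °C to rt
Reagents that add atoms: dibromomethane, BrCBr
Why: Non-basic Takai–Lombardo methylenation should take the C11 ketone (next to a CH) and leave the C14 ketone next to quaternary C1, without epimerising C10 or eliminating the acetonide oxygen.

Step 20
Reactants: 24 C14 ketone
Product: 25 14α-alcohol
Conditions: LiBH(s-Bu)3, THF, −78 °C
Reagents that add atoms: none
Why: The bulky hydride attacks equatorially, the axial path being blocked by the syn-axial C12–O bond, to give the axial 14α-OH cis to the acetonide.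

Step 21
Reactants: 25 alcohol
Product: 26 C14 TBS ether
Conditions: t-BuMe2SiOTf, 2,6-lutidine, CH2Cl2, 0 °C
Reagents that add atoms: tert-butyldimethylsilyl triflate, CC(C)(C)[Si](C)(C)OS(=O)(=O)C(F)(F)F
Why: Silylation of the hindered axial alcohol with the triflate gives the same protecting group as at C9, so both can be exchanged for acetate together.

Step 22
Reactants: 26 pivalate
Product: 27 C2 allylic alcohol
Conditions: i-Bu2AlH, CH2Cl2, −78 °C
Reagents that add atoms: none
Why: Reductive cleavage of the pivalate is safe here because no other carbonyl group is present.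

Step 23
Reactants: 27 allylic alcohol
Product: 28 cyclooctenone (C2 ketone, C3=C6)
Conditions: Dess–Martin periodinane, NaHCO3, CH2Cl2, rt
Reagents that add atoms: none
Why: Oxidation of the allylic alcohol gives the enone chromophore and removes the C2 epimer mixture.

Step 24
Reactants: 28 C7 triethylsilyl ether
Product: 29 C7 alcohol
Conditions: HF·pyridine, pyridine, THF, 0 °C
Reagents that add atoms: none
Why: Buffered HF cleaves the secondary triethylsilyl ether much faster than the two hindered TBS ethers.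

Step 25
Reactants: 29 C7 alcohol; 30 dichlorodimethylsilane; 31 propargyl alcohol
Product: 33 cyclooctenone with the dimethyl(propargyloxy)silyl ether on O7 (7S,9S), via chlorodimethylsilyl ether 32 (not isolated)
Conditions: Me2SiCl2 (5 equiv), Et3N, CH2Cl2, 0 °C; volatiles removed; propargyl alcohol, imidazole, CH2Cl2, 0 °C; used crude
Reagents that add atoms: dichlorodimethylsilane, C[Si](C)(Cl)Cl; propargyl alcohol, C#CCO
Why: Stepwise silylation with excess dichlorosilane and alcoholysis of the remaining Si–Cl bond is the standard way to a mixed dialkoxysilane tether.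

Step 26
Reactants: 33 tethered cyclooctenone
Product: 34 trans-fused cyclobutene photoadduct with seven-membered siloxane ring
Conditions: hν (365 nm), degassed MeCN (0.002 M), 0 °C
Reagents that add atoms: none
Why: Irradiation into the n→π* band gives, after intersystem crossing, the twisted enone triplet, whose β-carbon C6 adds to alkyne carbon C5 to leave a 1,4-diradical at C3/C4, which closes after spin inversion. The closest known reaction type is the intramolecular enone–alkyne [2+2] photocycloaddition with a temporary silicon tether, whose cyclobutene adducts are known precursors of ring-expanded 1,3-dienes. The seven-membered siloxane ring is closed by the first radical addition (7-exo-dig, bond C5–C6) and the four-membered ring by recombination of the diradical (bond C3–C4). Both new stereocentres are temporary: C6 is set by the tether, which should place H6 anti to H7, and C3 by collapse of the twisted diradical before it relaxes, which should leave H3 and H6 trans. The step needs head-to-head regiochemistry, secured by the short O–Si–O–CH2 tether from O7 that lets C5 reach only C6, and a trans ring fusion, favoured by the trans-like triplet of an eight-membered enone; light above 350 nm spares the PMB ether and the C11 methylene.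

Step 27
Reactants: 34 photoadduct
Product: 35 cyclobutene diol (C7–OH, C16–OH)
Conditions: HF·pyridine, pyridine, THF, 0 °C
Reagents that add atoms: none
Why: The dialkoxysilane is cleaved by fluoride far faster than the TBS ethers, and it has to go first because a tethered C5=C6 could not become the in-ring cis alkene.

Step 28
Reactants: 35 cyclobutene diol
Product: 36 ten-membered (3Z,5E)-dienone diol
Conditions: toluene (degassed, BHT), 100 °C
Reagents that add atoms: none
Why: Thermal conrotatory 4π electrocyclic opening of the trans-fused, acyl-activated cyclobutene turns both ring bonds inward to give the cis,cis-diene; C3 and C6 become sp2 and no stereocentre is created.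

Step 29
Reactants: 36 diol
Product: 37 C16 acetate
Conditions: AcCl (1.1 equiv), 2,4,6-collidine, CH2Cl2, −78 °C
Reagents that add atoms: acetyl chloride, CC(Cl)=O
Why: Low-temperature acylation should select the primary allylic hydroxyl over the hindered secondary C7 hydroxyl.

Step 30
Reactants: 37 C7 alcohol
Product: 38 C7 2-bromopropanoate (epimers at CHBr)
Conditions: 2-bromopropanoyl bromide, pyridine, CH2Cl2, −20 °C
Reagents that add atoms: 2-bromopropanoyl bromide, CC(Br)C(Br)=O
Why: Acylation with the acyl bromide puts C17–C19 on O7 as a Reformatsky donor; the CHBr configuration is lost in the enolate.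

Step 31
Reactants: 38 PMB ether
Product: 39 C8 alcohol
Conditions: DDQ, CH2Cl2/pH 7 buffer, 0 °C
Reagents that add atoms: none
Why: Oxidative PMB cleavage is orthogonal to the esters, silyl ethers, acetonide and the electron-poor dienone.

Step 32
Reactants: 39 C8 alcohol
Product: 40 C8 ketone
Conditions: Dess–Martin periodinane, NaHCO3, CH2Cl2, 0 °C
Reagents that add atoms: none
Why: Buffered periodinane oxidation gives the α-acyloxy ketone without base, so C7 should keep its configuration.

Step 33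
Reactants: 40 bromo ester ketone
Product: 41 β-hydroxy γ-lactone (8α-OH, 17-H β, C18 α)
Conditions: Zn dust (activated with Me3SiCl), THF, 0 °C to rt
Reagents that add atoms: none
Why: Intramolecular Reformatsky reaction: the zinc enolate adds to the C8 ketone through a zinc-bridged chelate, which should give the lactone trans-fused to the ten-membered ring (8-OH anti to H7) with the C17 methyl on the side of the C8 hydroxyl.

Step 34
Reactants: 41 dienone
Product: 42 2β-alcohol
Conditions: NaBH4, CeCl3·7H2O, MeOH, −40 °C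
Reagents that add atoms: none
Why: Luche 1,2-reduction; hydride should attack C2 from the face opposite the adjacent C1 methyl, giving the hydroxyl syn to C15, and lactone and acetate are untouched.

Step 35
Reactants: 42 bis-TBS ether
Product: 43 2,9,14-triol
Conditions: HF·pyridine (excess), THF, rt
Reagents that add atoms: none
Why: Fluoride removes both TBS ethers while the acetonide, the esters and the lactone remain.

Step 36
Reactants: 43 triol
Product: 44 2,9,14,16-tetraacetate
Conditions: Ac2O, DMAP, pyridine, rt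
Reagents that add atoms: acetic anhydride, CC(=O)OC(C)=O
Why: DMAP-catalysed acetylation takes the three secondary hydroxyls; the tertiary C8 hydroxyl is too hindered to react under these conditions.

Step 37
Reactants: 44 acetonide
Product: 45 12,13-diol
Conditions: AcOH/H2O (4:1), 45 °C
Reagents that add atoms: none
Why: Mild aqueous acid hydrolyses the acetonide without ionising the allylic acetates.

Step 38
Reactants: 45 allylic diol
Product: 46 11,20-epoxide (oxygen α)
Conditions: VO(acac)2 (5 mol %), t-BuOOH, CH2Cl2, 0 °C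
Reagents that add atoms: tert-butyl hydroperoxide, CC(C)(C)OO
Why: Vanadium-catalysed hydroxyl-directed epoxidation: the axial allylic C12 hydroxyl delivers oxygen to the α face of C11=C20, so the epoxide oxygen is syn to it, and the undirected diene should not react.

Step 39
Reactants: 46 epoxy diol
Product: 47 CNP0303383.2
Conditions: 3-methylbutanoic anhydride, DMAP, Et3N, CH2Cl2, rt
Reagents that add atoms: 3-methylbutanoic anhydride, CC(C)CC(=O)OC(=O)CC(C)C
Why: DMAP-catalysed acylation esterifies the C12 and C13 hydroxyls and leaves the tertiary C8 hydroxyl and the epoxide untouched.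

**Compound list**

1 | 2,4-O-ethylidene-D-erythrose, (2R,4R,5R)-5-hydroxy-2-methyl-1,3-dioxane-4-carbaldehyde | O=C[C@@H]1O[C@H](C)OC[C@H]1O | starting material
2 | (2R,4S,5R)-4-ethynyl-2-methyl-1,3-dioxan-5-ol | C#C[C@@H]1O[C@H](C)OC[C@H]1O | intermediate
3 | (2R,4S,5R)-4-ethynyl-5-[(4-methoxybenzyl)oxy]-2-methyl-1,3-dioxane | C#C[C@@H]1O[C@H](C)OC[C@H]1OCc2ccc(OC)cc2 | intermediate
4 | (2R,3S)-2-[(4-methoxybenzyl)oxy]pent-4-yne-1,3-diol | C#C[C@H](O)[C@H](OCc1ccc(OC)cc1)CO | intermediate
5 | (2R,3S)-2-[(4-methoxybenzyl)oxy]-1,3-bis(triethylsilyloxy)pent-4-yne | C#C[C@H](O[Si](CC)(CC)CC)[C@H](OCc1ccc(OC)cc1)CO[Si](CC)(CC)CC | intermediate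
6 | (2S,3S)-2-[(4-methoxybenzyl)oxy]-3-(triethylsilyloxy)pent-4-ynal | C#C[C@H](O[Si](CC)(CC)CC)[C@H](OCc1ccc(OC)cc1)C=O | intermediate
7 | 2,5-dimethoxybenzoyl chloride | COc1ccc(OC)c(C(Cl)=O)c1 | starting material
8 | (S)-2-(methoxymethyl)pyrrolidine | COC[C@@H]1CCCN1 | starting material
9 | (S)-(2,5-dimethoxyphenyl)[2-(methoxymethyl)pyrrolidin-1-yl]methanone | COC[C@@H]1CCCN1C(=O)c2cc(OC)ccc2OC | intermediate
10 | potassium amide enolate of the 1,4-dihydroarene | COC[C@@H]1CCCN1C([O-])=C2C=C(OC)CC=C2OC.[K+] | intermediate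
11 | (R)-1-methyl-2,5-dimethoxycyclohexa-2,5-diene-1-carboxamide of the auxiliary | COC[C@@H]1CCCN1C(=O)[C@]2(C)C=C(OC)CC=C2OC | intermediate
12 | (R)-2,5-dimethoxy-1-methylcyclohexa-2,5-diene-1-carbaldehyde | O=C[C@]1(C)C=C(OC)CC=C1OC | intermediate
13 | 1-(2,5-dimethoxy-1-methylcyclohexa-2,5-dien-1-yl)prop-2-yn-1-ol, quaternary centre as in 12, carbinol epimers | C#CC(O)[C@]1(C)C=C(OC)CC=C1OC | intermediate
14 | pivalate of 13 | C#CC(OC(=O)C(C)(C)C)[C@]1(C)C=C(OC)CC=C1OC | intermediate
15 | 2-methyl-2-[1-(pivaloyloxy)prop-2-ynyl]cyclohexane-1,4-dione (C14 and C11 ketones) | C#CC(OC(=O)C(C)(C)C)[C@]1(C)CC(=O)CCC1=O | intermediate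
16 | the corresponding cyclohex-2-ene-1,4-dione (C12=C13) | C#CC(OC(=O)C(C)(C)C)[C@]1(C)CC(=O)C=CC1=O | intermediate
17 | trimethylsilyl dienol ether of 16 (C10=C11–OSiMe3) | C#CC(OC(=O)C(C)(C)C)[C@]1(C)C=C(O[Si](C)(C)C)C=CC1=O | intermediate
18 | aldol adduct: enedione with the C6–C9 chain on C10, free C9–OH | C#C[C@H](O[Si](CC)(CC)CC)[C@H](OCc1ccc(OC)cc1)[C@@H](O)[C@H]2C(=O)C=CC(=O)[C@]2(C)C(OC(=O)C(C)(C)C)C#C | intermediate
19 | C9 TBS ether of 18 | C#C[C@H](O[Si](CC)(CC)CC)[C@H](OCc1ccc(OC)cc1)[C@@H](O[Si](C)(C)C(C)(C)C)[C@H]2C(=O)C=CC(=O)[C@]2(C)C(OC(=O)C(C)(C)C)C#C | intermediate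
20 | 12α,13α-diol of 19 | C#C[C@H](O[Si](CC)(CC)CC)[C@H](OCc1ccc(OC)cc1)[C@@H](O[Si](C)(C)C(C)(C)C)[C@H]2C(=O)[C@H](O)[C@H](O)C(=O)[C@]2(C)C(OC(=O)C(C)(C)C)C#C | intermediate
21 | 12,13-acetonide of 20 | C#C[C@H](O[Si](CC)(CC)CC)[C@H](OCc1ccc(OC)cc1)[C@@H](O[Si](C)(C)C(C)(C)C)[C@H]2C(=O)[C@@H]3OC(C)(C)O[C@@H]3C(=O)[C@]2(C)C(OC(=O)C(C)(C)C)C#C | intermediate
22 | bis-vinyl compound from 21 | C=C[C@H](O[Si](CC)(CC)CC)[C@H](OCc1ccc(OC)cc1)[C@@H](O[Si](C)(C)C(C)(C)C)[C@H]2C(=O)[C@@H]3OC(C)(C)O[C@@H]3C(=O)[C@]2(C)C(OC(=O)C(C)(C)C)C=C | intermediate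
23 | bicyclic cyclooctene (cis C3=C6), C11 and C14 ketones, C2 pivalate | CC[Si](CC)(CC)O[C@@H]1[C@H](OCc2ccc(OC)cc2)[C@@H](O[Si](C)(C)C(C)(C)C)[C@H]3C(=O)[C@@H]4OC(C)(C)O[C@@H]4C(=O)[C@]3(C)C(OC(=O)C(C)(C)C)/C=C\1 | intermediate
24 | C11 methylene compound | CC[Si](CC)(CC)O[C@@H]1[C@H](OCc2ccc(OC)cc2)[C@@H](O[Si](C)(C)C(C)(C)C)[C@H]3C(=C)[C@@H]4OC(C)(C)O[C@@H]4C(=O)[C@]3(C)C(OC(=O)C(C)(C)C)/C=C\1 | intermediate
25 | 14α-alcohol | CC[Si](CC)(CC)O[C@@H]1[C@H](OCc2ccc(OC)cc2)[C@@H](O[Si](C)(C)C(C)(C)C)[C@H]3C(=C)[C@@H]4OC(C)(C)O[C@@H]4[C@H](O)[C@]3(C)C(OC(=O)C(C)(C)C)/C=C\1 | intermediate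
26 | C14 TBS ether | CC[Si](CC)(CC)O[C@@H]1[C@H](OCc2ccc(OC)cc2)[C@@H](O[Si](C)(C)C(C)(C)C)[C@H]3C(=C)[C@@H]4OC(C)(C)O[C@@H]4[C@H](O[Si](C)(C)C(C)(C)C)[C@]3(C)C(OC(=O)C(C)(C)C)/C=C\1 | intermediate
27 | C2 allylic alcohol (epimers) | CC[Si](CC)(CC)O[C@@H]1[C@H](OCc2ccc(OC)cc2)[C@@H](O[Si](C)(C)C(C)(C)C)[C@H]3C(=C)[C@@H]4OC(C)(C)O[C@@H]4[C@H](O[Si](C)(C)C(C)(C)C)[C@]3(C)C(O)/C=C\1 | intermediate
28 | cyclooctenone, C7 triethylsilyl ether | CC[Si](CC)(CC)O[C@@H]1[C@H](OCc2ccc(OC)cc2)[C@@H](O[Si](C)(C)C(C)(C)C)[C@H]3C(=C)[C@@H]4OC(C)(C)O[C@@H]4[C@H](O[Si](C)(C)C(C)(C)C)[C@]3(C)C(=O)/C=C\1 | intermediate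
29 | cyclooctenone, free C7–OH | O[C@@H]1[C@H](OCc2ccc(OC)cc2)[C@@H](O[Si](C)(C)C(C)(C)C)[C@H]3C(=C)[C@@H]4OC(C)(C)O[C@@H]4[C@H](O[Si](C)(C)C(C)(C)C)[C@]3(C)C(=O)/C=C\1 | intermediate
30 | dichlorodimethylsilane | C[Si](C)(Cl)Cl | starting material
31 | propargyl alcohol | C#CCO | starting material
32 | chlorodimethylsilyl ether of 29 | C[Si](C)(Cl)O[C@@H]1[C@H](OCc2ccc(OC)cc2)[C@@H](O[Si](C)(C)C(C)(C)C)[C@H]3C(=C)[C@@H]4OC(C)(C)O[C@@H]4[C@H](O[Si](C)(C)C(C)(C)C)[C@]3(C)C(=O)/C=C\1 | intermediate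
33 | cyclooctenone with silicon-tethered alkyne (photoprecursor) | C#CCO[Si](C)(C)O[C@@H]1[C@H](OCc2ccc(OC)cc2)[C@@H](O[Si](C)(C)C(C)(C)C)[C@H]3C(=C)[C@@H]4OC(C)(C)O[C@@H]4[C@H](O[Si](C)(C)C(C)(C)C)[C@]3(C)C(=O)/C=C\1 | intermediate
34 | trans-fused cyclobutene photoadduct (H3 β, H6 α) | C[Si]1(C)O[C@@H]2[C@H](OCc3ccc(OC)cc3)[C@@H](O[Si](C)(C)C(C)(C)C)[C@H]4C(=C)[C@@H]5OC(C)(C)O[C@@H]5[C@H](O[Si](C)(C)C(C)(C)C)[C@]4(C)C(=O)[C@@H]6C=C(CO1)[C@@H]26 | intermediate
35 | cyclobutene diol (C7–OH, C16–OH) | O[C@@H]1[C@H](OCc2ccc(OC)cc2)[C@@H](O[Si](C)(C)C(C)(C)C)[C@H]3C(=C)[C@@H]4OC(C)(C)O[C@@H]4[C@H](O[Si](C)(C)C(C)(C)C)[C@]3(C)C(=O)[C@@H]5C=C(CO)[C@@H]15 | intermediate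
36 | ten-membered (3Z,5E)-dienone, C7–OH and C16–OH free | OCC1=C/[C@H](O)[C@H](OCc2ccc(OC)cc2)[C@@H](O[Si](C)(C)C(C)(C)C)[C@H]3C(=C)[C@@H]4OC(C)(C)O[C@@H]4[C@H](O[Si](C)(C)C(C)(C)C)[C@]3(C)C(=O)/C=C\1 | intermediate
37 | C16 acetate | CC(=O)OCC1=C/[C@H](O)[C@H](OCc2ccc(OC)cc2)[C@@H](O[Si](C)(C)C(C)(C)C)[C@H]3C(=C)[C@@H]4OC(C)(C)O[C@@H]4[C@H](O[Si](C)(C)C(C)(C)C)[C@]3(C)C(=O)/C=C\1 | intermediate
38 | C7 2-bromopropanoate | CC(=O)OCC1=C/[C@H](OC(=O)C(C)Br)[C@H](OCc2ccc(OC)cc2)[C@@H](O[Si](C)(C)C(C)(C)C)[C@H]3C(=C)[C@@H]4OC(C)(C)O[C@@H]4[C@H](O[Si](C)(C)C(C)(C)C)[C@]3(C)C(=O)/C=C\1 | intermediate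
39 | C8 alcohol | CC(=O)OCC1=C/[C@H](OC(=O)C(C)Br)[C@H](O)[C@@H](O[Si](C)(C)C(C)(C)C)[C@H]2C(=C)[C@@H]3OC(C)(C)O[C@@H]3[C@H](O[Si](C)(C)C(C)(C)C)[C@]2(C)C(=O)/C=C\1 | intermediate
40 | C8 ketone | CC(=O)OCC1=C/[C@H](OC(=O)C(C)Br)C(=O)[C@@H](O[Si](C)(C)C(C)(C)C)[C@H]2C(=C)[C@@H]3OC(C)(C)O[C@@H]3[C@H](O[Si](C)(C)C(C)(C)C)[C@]2(C)C(=O)/C=C\1 | intermediate
41 | 8-hydroxy lactone, C2 ketone | CC(=O)OCC1=C/[C@@H]2OC(=O)[C@H](C)[C@@]2(O)[C@@H](O[Si](C)(C)C(C)(C)C)[C@H]3C(=C)[C@@H]4OC(C)(C)O[C@@H]4[C@H](O[Si](C)(C)C(C)(C)C)[C@]3(C)C(=O)/C=C\1 | intermediate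
42 | 2β-alcohol | CC(=O)OCC1=C/[C@@H]2OC(=O)[C@H](C)[C@@]2(O)[C@@H](O[Si](C)(C)C(C)(C)C)[C@H]3C(=C)[C@@H]4OC(C)(C)O[C@@H]4[C@H](O[Si](C)(C)C(C)(C)C)[C@]3(C)[C@@H](O)/C=C\1 | intermediate
43 | 2,9,14-triol | CC(=O)OCC1=C/[C@@H]2OC(=O)[C@H](C)[C@@]2(O)[C@@H](O)[C@H]3C(=C)[C@@H]4OC(C)(C)O[C@@H]4[C@H](O)[C@]3(C)[C@@H](O)/C=C\1 | intermediate
44 | 2,9,14,16-tetraacetate, 12,13-acetonide | CC(=O)OCC1=C/[C@@H]2OC(=O)[C@H](C)[C@@]2(O)[C@@H](OC(C)=O)[C@H]3C(=C)[C@@H]4OC(C)(C)O[C@@H]4[C@H](OC(C)=O)[C@]3(C)[C@@H](OC(C)=O)/C=C\1 | intermediate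
45 | tetraacetate 12,13-diol | CC(=O)OCC1=C/[C@@H]2OC(=O)[C@H](C)[C@@]2(O)[C@@H](OC(C)=O)[C@H]3C(=C)[C@H](O)[C@H](O)[C@H](OC(C)=O)[C@]3(C)[C@@H](OC(C)=O)/C=C\1 | intermediate
46 | 11,20-epoxy diol | CC(=O)OCC1=C/[C@@H]2OC(=O)[C@H](C)[C@@]2(O)[C@@H](OC(C)=O)[C@H]3[C@@]4(CO4)[C@H](O)[C@H](O)[C@H](OC(C)=O)[C@]3(C)[C@@H](OC(C)=O)/C=C\1 | intermediate
47 | CNP0303383.2 | CC(=O)OCC1=C/[C@@H]2OC(=O)[C@H](C)[C@@]2(O)[C@@H](OC(C)=O)[C@H]2[C@@]3(CO3)[C@H](OC(=O)CC(C)C)[C@H](OC(=O)CC(C)C)[C@H](OC(C)=O)[C@]2(C)[C@@H](OC(C)=O)/C=C\1 | target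

**Step count and risks**

Total steps: 39. Longest linear sequence: 34 steps (steps 6 to 39, from 7 and 8 to 47); the aldehyde 6 is made in 5 steps in parallel.

Steps most likely to fail:

- **Step 26.** The 1,4-diradical may collapse to the cis-fused cyclobutene instead of the trans-fused one. The fallback sets out from 33 and accepts the cis-fused photoadduct F1. Its tether is cleaved with HF·pyridine to the cis-fused cyclobutene diol F2. Thermal conrotatory opening then gives the dienone F3, which carries one trans in-ring alkene (drawn as 5Z). Iodine-catalysed or triplet-sensitised Z-to-E isomerisation (I2 cat., visible light, benzene) should relax it to the cis,cis-dienone, and the route is rejoined at 36.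

- **Step 13.** The enol silane may attack on the face of C10 syn to the C1 side chain while the chelate still fixes C9. The fallback sets out from 16 and 6 and replaces kinetic face selection by thermodynamic control. The resulting C10-epimeric aldol F4 is silylated as in step 14 to the C10-epimeric TBS ether F5. C10, which is α to the C11 ketone, is then equilibrated with DBU (CH2Cl2, 0 °C) to the isomer with the C2 and C9 chains trans, and the route is rejoined at 19.

- **Step 33.** The zinc enolate may close with the C17 methyl on the wrong face. The fallback sets out from 40 and sets C17 after the ring closure. The C17-epimeric hydroxy lactone F6 is equilibrated at the carbon α to the lactone carbonyl with DBU in toluene at rt, which should favour the methyl group away from the C9 substituent on the lactone face, and the route is rejoined at 41.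

Further compounds
F1 | step 26 | cis-fused cyclobutene photoadduct (C3 epimer of 34) | C[Si]1(C)O[C@@H]2[C@H](OCc3ccc(OC)cc3)[C@@H](O[Si](C)(C)C(C)(C)C)[C@H]4C(=C)[C@@H]5OC(C)(C)O[C@@H]5[C@H](O[Si](C)(C)C(C)(C)C)[C@]4(C)C(=O)[C@H]6C=C(CO1)[C@@H]26
F2 | step 26 | cis-fused cyclobutene diol (C3 epimer of 35) | O[C@@H]1[C@H](OCc2ccc(OC)cc2)[C@@H](O[Si](C)(C)C(C)(C)C)[C@H]3C(=C)[C@@H]4OC(C)(C)O[C@@H]4[C@H](O[Si](C)(C)C(C)(C)C)[C@]3(C)C(=O)[C@H]5C=C(CO)[C@@H]15
F3 | step 26 | (3Z,5Z)-dienone diol (5Z isomer of 36) | OCC1=C\[C@H](O)[C@H](OCc2ccc(OC)cc2)[C@@H](O[Si](C)(C)C(C)(C)C)[C@H]3C(=C)[C@@H]4OC(C)(C)O[C@@H]4[C@H](O[Si](C)(C)C(C)(C)C)[C@]3(C)C(=O)/C=C\1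
F4 | step 13 | C10 epimer of aldol adduct 18 | C#C[C@H](O[Si](CC)(CC)CC)[C@H](OCc1ccc(OC)cc1)[C@@H](O)[C@@H]2C(=O)C=CC(=O)[C@]2(C)C(OC(=O)C(C)(C)C)C#C
F5 | step 13 | C10 epimer of TBS ether 19 | C#C[C@H](O[Si](CC)(CC)CC)[C@H](OCc1ccc(OC)cc1)[C@@H](O[Si](C)(C)C(C)(C)C)[C@@H]2C(=O)C=CC(=O)[C@]2(C)C(OC(=O)C(C)(C)C)C#C
F6 | step 33 | C17 epimer of hydroxy lactone 41 | CC(=O)OCC1=C/[C@@H]2OC(=O)[C@@H](C)[C@@]2(O)[C@@H](O[Si](C)(C)C(C)(C)C)[C@H]3C(=C)[C@@H]4OC(C)(C)O[C@@H]4[C@H](O[Si](C)(C)C(C)(C)C)[C@]3(C)C(=O)/C=C\1
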